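**Retrosynthetic overview**

1. The ten-membered carbocycle and the α-methylene-γ-lactone are closed last and together, by a C6–C7 Nozaki–Hiyama allylation/lactonisation of bromo-enal 27, followed by C8–O desilylation. The bromomethyl-acrylate arm comes from the C7 aldehyde (Morita–Baylis–Hillman, SN2′ bromination).
2. The 3(2H)-furanone O–C3=C2–C1(=O)–C10 is not closed as a five-membered ring. It grows out of the three-membered oxirane O–C10–C9 of epoxy ynone 13 (two atoms fewer) by a gold-catalysed ring expansion in which the side-chain acid 18 captures C9; the ester, the furanone and the C9/C10 stereo-pair arise in one operation.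
3. Enabling feature: oxirane carbon C10 carries the ynone carbonyl C1. This holds the oxirane oxygen 1,4 to alkyne carbon C3 (5-endo-dig) and leaves C9 as the only SN2-competent carbon of the oxiranium ion, while C10 keeps its C–O bond.
4. 13 comes from Sharpless epoxy aldehyde 8 (from (R)-but-3-ene-1,2-diol by Wittig, DIBAL-H, asymmetric epoxidation) and the acetylide of PMB-protected (Z)-3-methylpent-2-en-4-yn-1-ol; 18 comes from 3-methylfuran-2(5H)-one.
5. Ring order: oxirane (step 5) → furanone by 3→5 expansion (step 13) → ten-membered ring and lactone (step 20).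

Key step: step 13

Remark: atom numbers C1–C15 are those of the germacrane skeleton of the target (C1 ketone, C3 and C10 bear the ring oxygen, C6/C12 the lactone, C8 the OH, C9 the ester); compounds 1, 4, 9, 14 and 23 are taken as commercial; TBS = tert-butyldimethylsilyl, PMB = 4-methoxybenzyl.

**Route**

Step 1
Reactants: 1 (R)-but-3-ene-1,2-diol
Product: 2 (R)-3,4-bis(TBS-oxy)but-1-ene
Conditions: TBSCl, imidazole, DMF, rt
Reagents that add atoms: tert-butyldimethylsilyl chloride, CC(C)(C)[Si](C)(C)Cl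
Why: Imidazole-mediated silylation of both hydroxyls; the stereocentre (future C8) is not touched.

Step 2
Reactants: 2 (R)-3,4-bis(TBS-oxy)but-1-ene
Product: 3 (S)-2,3-bis(TBS-oxy)propanal
Conditions: O3, CH2Cl2, −78 °C; then PPh3, −78 °C → rt
Reagents that add atoms: ozone, [O-][O+]=O
Why: Ozonolysis with reductive work-up cleaves the only alkene to the α-silyloxy aldehyde under non-basic conditions, so the α-centre should be kept (the descriptor changes only through CIP priorities).

Step 3
Reactants: 3 (S)-2,3-bis(TBS-oxy)propanal; 4 ethyl 2-(triphenylphosphoranylidene)propanoate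
Product: 5 ethyl (2E,4R)-4,5-bis(TBS-oxy)-2-methylpent-2-enoate
Conditions: CH2Cl2, rt
Reagents that add atoms: none
Why: Wittig olefination with a stabilised α-methyl ylide should give the (E)-trisubstituted enoate under neutral conditions that do not epimerise the aldehyde.

Step 4
Reactants: 5 ethyl (2E,4R)-4,5-bis(TBS-oxy)-2-methylpent-2-enoate
Product: 6 (2E,4R)-4,5-bis(TBS-oxy)-2-methylpent-2-en-1-ol
Conditions: DIBAL-H, CH2Cl2, −78 °C; Rochelle salt work-up
Reagents that add atoms: none
Why: DIBAL-H 1,2-reduction of the enoate to the allylic alcohol needed for the directed epoxidation.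

Step 5
Reactants: 6 (2E,4R)-4,5-bis(TBS-oxy)-2-methylpent-2-en-1-ol
Product: 7 {(2R,3R)-3-[(1S)-1,2-bis(TBS-oxy)ethyl]-2-methyloxiran-2-yl}methanol
Conditions: Ti(OiPr)4 (cat.), D-(−)-diethyl tartrate (cat.), t-BuOOH, 4 Å MS, CH2Cl2, −20 °C
Reagents that add atoms: tert-butyl hydroperoxide, CC(C)(C)OO
Why: Sharpless asymmetric epoxidation; D-(−)-tartrate should deliver oxygen to the face that gives the (2R,3R)-oxirane under reagent control, which fixes C10 directly and C9 for the later inversion.

Step 6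
Reactants: 7 {(2R,3R)-3-[(1S)-1,2-bis(TBS-oxy)ethyl]-2-methyloxiran-2-yl}methanol
Product: 8 (2S,3R)-3-[(1S)-1,2-bis(TBS-oxy)ethyl]-2-methyloxirane-2-carbaldehyde
Conditions: Dess–Martin periodinane, NaHCO3, CH2Cl2, 0 °C → rt
Reagents that add atoms: none
Why: Dess–Martin oxidation of the primary alcohol; the aldehyde α-carbon (C10) is quaternary and cannot epimerise.

Step 7
Reactants: 9 (Z)-3-methylpent-2-en-4-yn-1-ol
Product: 10 1-methoxy-4-({[(2Z)-3-methylpent-2-en-4-yn-1-yl]oxy}methyl)benzene (PMB ether of 9)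
Conditions: NaH, PMBCl, Bu4NI (cat.), THF/DMF, 0 °C → rt
Reagents that add atoms: 4-methoxybenzyl chloride, COc1ccc(CCl)cc1
Why: Williamson etherification of the alkoxide; the Z-enyne, which carries C2–C6 and C15, is unchanged.

Step 8
Reactants: 10 PMB ether of (Z)-3-methylpent-2-en-4-yn-1-ol; 8 (2S,3R)-3-[(1S)-1,2-bis(TBS-oxy)ethyl]-2-methyloxirane-2-carbaldehyde
Product: 12 (4Z)-1-{3-[(1S)-1,2-bis(TBS-oxy)ethyl]-2-methyloxiran-2-yl}-6-(PMB-oxy)-4-methylhex-4-en-2-yn-1-ol (oxirane as in 8; C1 epimers), via lithium acetylide 11 (not isolated)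
Conditions: n-BuLi, THF, −78 °C; then 8, −78 °C
Reagents that add atoms: none
Why: Acetylide 1,2-addition to the aldehyde at low temperature, chemoselective over the trisubstituted oxirane; the new carbinol centre is removed in the next step.

Step 9
Reactants: 12 epoxy propargylic alcohol (C1 epimers)
Product: 13 (4Z)-1-{(2S,3R)-3-[(1S)-1,2-bis(TBS-oxy)ethyl]-2-methyloxiran-2-yl}-6-(PMB-oxy)-4-methylhex-4-en-2-yn-1-one
Conditions: Dess–Martin periodinane, NaHCO3, CH2Cl2, 0 °C
Reagents that add atoms: none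
Why: Buffered Dess–Martin oxidation of the propargylic alcohol gives the α,β-epoxy ynone and leaves the oxirane, silyl ethers and PMB ether intact.

Step 10
Reactants: 14 3-methylfuran-2(5H)-one
Product: 16 4-methoxybenzyl (2Z)-4-hydroxy-2-methylbut-2-enoate, via potassium carboxylate 15 (not isolated)
Conditions: KOH, MeOH/H2O, rt; evaporate; then PMBCl, DMF, rt
Reagents that add atoms: potassium hydroxide, [K+].[OH-]; 4-methoxybenzyl chloride, COc1ccc(CCl)cc1
Why: Saponification opens the butenolide to the hydroxy carboxylate, whose Z geometry is fixed by the ring, and carboxylate O-alkylation gives the ester without touching the alkene.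

Step 11
Reactants: 16 4-methoxybenzyl (2Z)-4-hydroxy-2-methylbut-2-enoate
Product: 17 4-methoxybenzyl (2Z)-4-acetoxy-2-methylbut-2-enoate
Conditions: Ac2O, pyridine, DMAP (cat.), CH2Cl2, 0 °C
Reagents that add atoms: acetic anhydride, CC(=O)OC(C)=O
Why: Acetylation of the primary allylic alcohol, done at once so that the hydroxy ester cannot relactonise.

Step 12
Reactants: 17 4-methoxybenzyl (2Z)-4-acetoxy-2-methylbut-2-enoate
Product: 18 (2Z)-4-acetoxy-2-methylbut-2-enoic acid
Conditions: TFA, anisole, CH2Cl2, 0 °C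
Reagents that add atoms: none
Why: Acidolysis of the PMB ester through the stabilised benzylic cation (trapped by anisole); the acetate and the Z-alkene should survive cold TFA.

Step 13
Reactants: 13 α,β-epoxy ynone; 18 (2Z)-4-acetoxy-2-methylbut-2-enoic acid
Product: 20 (1S,2S)-2,3-bis(TBS-oxy)-1-{(2S)-2-methyl-3-oxo-5-[(2Z)-4-(PMB-oxy)but-2-en-2-yl]-2,3-dihydrofuran-2-yl}propyl (2Z)-4-acetoxy-2-methylbut-2-enoate, via oxiranium vinylgold ion 19 (not isolated)
Conditions: Ph3PAuNTf2 (cat.), 18 (excess), 4 Å MS, CH2Cl2, 0 °C → rt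
Reagents that add atoms: none
Why: Proposed new method: the cationic gold(I) π-acid activates the ynone triple bond C2≡C3, the oxirane oxygen (held 1,4 to C3 through C10–C1) attacks C3 to give the bicyclic oxiranium/vinyl-gold ion 19 in which the five-membered ring O–C3=C2–C1(=O)–C10 already exists, and acid 18 then opens the three-membered ring of 19 at C9 by SN2 before protodeauration at C2 releases 20 and the catalyst, so that the oxirane O–C10–C9 is expanded to the furanone by exchange of its O–C9 bond for an O–C3 bond. The closest known reaction types are the gold-catalysed 5-endo cyclisation of α′-hydroxy ynones to 3(2H)-furanones and gold-catalysed epoxide–alkyne cascades in which the epoxide oxygen adds to the activated alkyne and an external O-nucleophile opens the resulting oxonium ion; new is the combination on an α,β-epoxy ynone with a carboxylic acid as terminating nucleophile. Only the furanone ring is closed, by 5-endo-dig O–C3 bond formation, while the oxirane is opened. C10 is retained from the Sharpless oxirane because its C–O bond is never broken, and C9 is set by inversion in the SN2 opening, so both centres derive from step 5. The step needs opening of 19 at C9 and not at C10, which should be secured because C10 is fully substituted, α to the C1 carbonyl and part of the new ring; it also needs attack of the oxirane oxygen to outrun intermolecular hydro-acyloxylation of the alkyne, which the five-membered intramolecular transition state and the ynone polarisation (electrophilic C3) favour.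

Step 14
Reactants: 20 furanone ester with C7 and C8 TBS ethers
Product: 21 (1S,2S)-2-(TBS-oxy)-3-hydroxy-1-{(2S)-2-methyl-3-oxo-5-[(2Z)-4-(PMB-oxy)but-2-en-2-yl]-2,3-dihydrofuran-2-yl}propyl (2Z)-4-acetoxy-2-methylbut-2-enoate
Conditions: HF·pyridine, pyridine, THF, 0 °C
Reagents that add atoms: none
Why: Buffered HF·pyridine should cleave the primary (C7) TBS ether much faster than the hindered secondary (C8) one, and the esters and the PMB ether are stable to it.

Step 15
Reactants: 21 C7 primary alcohol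
Product: 22 (1S,2R)-2-(TBS-oxy)-3-oxo-1-{(2S)-2-methyl-3-oxo-5-[(2Z)-4-(PMB-oxy)but-2-en-2-yl]-2,3-dihydrofuran-2-yl}propyl (2Z)-4-acetoxy-2-methylbut-2-enoate (C7 aldehyde; C8 unchanged, descriptor changes by CIP only)
Conditions: Dess–Martin periodinane, NaHCO3, CH2Cl2, 0 °C
Reagents that add atoms: none
Why: Buffered Dess–Martin oxidation gives the α-silyloxy aldehyde without base, and it is used at once.

Step 16
Reactants: 22 C7 aldehyde; 23 methyl acrylate
Product: 24 Morita–Baylis–Hillman adduct, methyl 2-[hydroxy(C8)methyl]acrylate at C7 (C7 epimers; C8, C9, C10 as in 20)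
Conditions: DABCO, methyl acrylate (excess, co-solvent), rt
Reagents that add atoms: none
Why: Morita–Baylis–Hillman reaction, chemoselective for the only aldehyde; the new C7 carbinol centre is irrelevant because C7 becomes sp2 in the next step.

Step 17
Reactants: 24 Morita–Baylis–Hillman adduct
Product: 25 methyl (2Z,4S,5S)-5-{[(2Z)-4-acetoxy-2-methylbut-2-enoyl]oxy}-2-(bromomethyl)-4-(TBS-oxy)-5-{(2S)-2-methyl-3-oxo-5-[(2Z)-4-(PMB-oxy)but-2-en-2-yl]-2,3-dihydrofuran-2-yl}pent-2-enoate
Conditions: NBS, Me2S, CH2Cl2, −20 °C → rt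
Reagents that add atoms: N-bromosuccinimide, O=C1CCC(=O)N1Br
Why: Corey–Kim-type activation of the allylic alcohol and SN2′ delivery of bromide with allylic transposition should give the thermodynamically preferred (Z)-2-(bromomethyl)enoate.

Step 18
Reactants: 25 allylic bromide with C6 PMB ether
Product: 26 the corresponding C6 allylic alcohol, (2Z)-4-hydroxybut-2-en-2-yl on the furanone
Conditions: DDQ, CH2Cl2/pH 7 buffer, 0 °C
Reagents that add atoms: none
Why: Oxidative PMB cleavage by DDQ (benzylic hydride abstraction, hydrolysis of the oxocarbenium ion) under neutral conditions that spare the allylic bromide, silyl ether and esters.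

Step 19
Reactants: 26 C6 allylic alcohol
Product: 27 the corresponding (Z)-enal, (2Z)-4-oxobut-2-en-2-yl on the furanone
Conditions: Dess–Martin periodinane, NaHCO3, CH2Cl2, 0 °C
Reagents that add atoms: none
Why: Neutral Dess–Martin oxidation should give the Z-enal without Z/E isomerisation, and it is used at once.

Step 20
Reactants: 27 bromo-enal
Product: 29 8-O-TBS ether of the target, (6R,7S,8S,9S,10S), via hydroxy ester 28 (not isolated)
Conditions: CrCl2, DMF/THF, rt, high dilution (slow addition); lactonisation on work-up (cat. TsOH if incomplete)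
Reagents that add atoms: none
Why: Intramolecular Nozaki–Hiyama (Barbier-type) allylation: the allylchromium(III) adds through its γ-carbon C7 to the enal in a chair transition state to form C6–C7 and the ten-membered ring, and the C6 alkoxide then closes the lactone onto the methyl ester; the 6,7-trans and 7,8-anti relationships are expected from macrocyclic control (tether atoms C5 and C8 pseudo-equatorial, attack anti to the C8–OTBS bond) but are not secured by acyclic precedent.

Step 21
Reactants: 29 8-O-TBS ether of the target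
Product: 30 (6R,7R,8S,9S,10S)-9-{[(2Z)-4-acetoxy-2-methylbut-2-enoyl]oxy}-8-hydroxy-1-oxo-3,10-epoxygermacra-2,4Z,11(13)-trien-12,6-olide (CNP0523348.1)
Conditions: HF·pyridine, THF, 0 °C → rt
Reagents that add atoms: none
Why: Mildly acidic fluoride desilylation frees the C8 hydroxyl and should leave the acetate, the unsaturated esters, the lactone and the furanone intact without 9→8 acyl migration.

**Compound list**

1 | (R)-but-3-ene-1,2-diol | C=C[C@@H](O)CO | starting material
2 | (R)-3,4-bis(TBS-oxy)but-1-ene | C=C[C@@H](O[Si](C)(C)C(C)(C)C)CO[Si](C)(C)C(C)(C)C | intermediate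
3 | (S)-2,3-bis(TBS-oxy)propanal | O=C[C@@H](O[Si](C)(C)C(C)(C)C)CO[Si](C)(C)C(C)(C)C | intermediate
4 | ethyl 2-(triphenylphosphoranylidene)propanoate | CCOC(=O)C(C)=P(c1ccccc1)(c1ccccc1)c1ccccc1 | starting material
5 | ethyl (2E,4R)-4,5-bis(TBS-oxy)-2-methylpent-2-enoate | CCOC(=O)/C(C)=C/[C@@H](O[Si](C)(C)C(C)(C)C)CO[Si](C)(C)C(C)(C)C | intermediate
6 | (2E,4R)-4,5-bis(TBS-oxy)-2-methylpent-2-en-1-ol | OC/C(C)=C/[C@@H](O[Si](C)(C)C(C)(C)C)CO[Si](C)(C)C(C)(C)C | intermediate
7 | {(2R,3R)-3-[(1S)-1,2-bis(TBS-oxy)ethyl]-2-methyloxiran-2-yl}methanol | OC[C@@]1(C)O[C@@H]1[C@@H](O[Si](C)(C)C(C)(C)C)CO[Si](C)(C)C(C)(C)C | intermediate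
8 | (2S,3R)-3-[(1S)-1,2-bis(TBS-oxy)ethyl]-2-methyloxirane-2-carbaldehyde | O=C[C@@]1(C)O[C@@H]1[C@@H](O[Si](C)(C)C(C)(C)C)CO[Si](C)(C)C(C)(C)C | intermediate
9 | (Z)-3-methylpent-2-en-4-yn-1-ol | C#C/C(C)=C\CO | starting material
10 | 1-methoxy-4-({[(2Z)-3-methylpent-2-en-4-yn-1-yl]oxy}methyl)benzene | C#C/C(C)=C\COCc1ccc(OC)cc1 | intermediate
11 | lithium acetylide of 10 | [Li]C#C/C(C)=C\COCc1ccc(OC)cc1 | intermediate
12 | (4Z)-1-{3-[(1S)-1,2-bis(TBS-oxy)ethyl]-2-methyloxiran-2-yl}-6-(PMB-oxy)-4-methylhex-4-en-2-yn-1-ol (oxirane as in 8, C1 epimers) | OC(C#C/C(C)=C\COCc1ccc(OC)cc1)[C@@]2(C)O[C@@H]2[C@@H](O[Si](C)(C)C(C)(C)C)CO[Si](C)(C)C(C)(C)C | intermediate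
13 | (4Z)-1-{(2S,3R)-3-[(1S)-1,2-bis(TBS-oxy)ethyl]-2-methyloxiran-2-yl}-6-(PMB-oxy)-4-methylhex-4-en-2-yn-1-one | O=C(C#C/C(C)=C\COCc1ccc(OC)cc1)[C@@]2(C)O[C@@H]2[C@@H](O[Si](C)(C)C(C)(C)C)CO[Si](C)(C)C(C)(C)C | intermediate
14 | 3-methylfuran-2(5H)-one | CC1=CCOC1=O | starting material
15 | potassium (2Z)-4-hydroxy-2-methylbut-2-enoate | [K+].[O-]C(=O)/C(C)=C\CO | intermediate
16 | 4-methoxybenzyl (2Z)-4-hydroxy-2-methylbut-2-enoate | COc1ccc(COC(=O)/C(C)=C\CO)cc1 | intermediate
17 | 4-methoxybenzyl (2Z)-4-acetoxy-2-methylbut-2-enoate | COc1ccc(COC(=O)/C(C)=C\COC(C)=O)cc1 | intermediate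
18 | (2Z)-4-acetoxy-2-methylbut-2-enoic acid | OC(=O)/C(C)=C\COC(C)=O | intermediate
19 | bicyclic oxiranium vinylgold ion (1-oxoniabicyclo[3.1.0]hex-2-en-4-one core, O bonded to C3, C10 and C9; C2–AuPPh3), triflimide salt | O=C1C([Au-][P+](c2ccccc2)(c2ccccc2)c2ccccc2)=C(/C(C)=C\COCc2ccc(OC)cc2)[O+]3[C@@]1(C)[C@H]3[C@@H](O[Si](C)(C)C(C)(C)C)CO[Si](C)(C)C(C)(C)C.[N-](S(=O)(=O)C(F)(F)F)S(=O)(=O)C(F)(F)F | intermediate
20 | (1S,2S)-2,3-bis(TBS-oxy)-1-{(2S)-2-methyl-3-oxo-5-[(2Z)-4-(PMB-oxy)but-2-en-2-yl]-2,3-dihydrofuran-2-yl}propyl (2Z)-4-acetoxy-2-methylbut-2-enoate | COc1ccc(COC/C=C(/C)C2=CC(=O)[C@@](C)(O2)[C@@H](OC(=O)/C(C)=C\COC(C)=O)[C@@H](O[Si](C)(C)C(C)(C)C)CO[Si](C)(C)C(C)(C)C)cc1 | intermediate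
21 | C7 primary alcohol of 20 (C8 TBS ether kept) | COc1ccc(COC/C=C(/C)C2=CC(=O)[C@@](C)(O2)[C@@H](OC(=O)/C(C)=C\COC(C)=O)[C@@H](O[Si](C)(C)C(C)(C)C)CO)cc1 | intermediate
22 | C7 aldehyde of 21 | COc1ccc(COC/C=C(/C)C2=CC(=O)[C@@](C)(O2)[C@@H](OC(=O)/C(C)=C\COC(C)=O)[C@@H](O[Si](C)(C)C(C)(C)C)C=O)cc1 | intermediate
23 | methyl acrylate | C=CC(=O)OC | starting material
24 | Morita–Baylis–Hillman adduct at C7 (C7 epimers) | COc1ccc(COC/C=C(/C)C2=CC(=O)[C@@](C)(O2)[C@@H](OC(=O)/C(C)=C\COC(C)=O)[C@@H](O[Si](C)(C)C(C)(C)C)C(O)C(=C)C(=O)OC)cc1 | intermediate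
25 | methyl (2Z,4S,5S)-2-(bromomethyl)pent-2-enoate carrying C8-OTBS, the C9 ester, the furanone and the C6 PMB ether | COc1ccc(COC/C=C(/C)C2=CC(=O)[C@@](C)(O2)[C@@H](OC(=O)/C(C)=C\COC(C)=O)[C@@H](O[Si](C)(C)C(C)(C)C)/C=C(\CBr)C(=O)OC)cc1 | intermediate
26 | C6 allylic alcohol of 25 | OC/C=C(/C)C1=CC(=O)[C@@](C)(O1)[C@@H](OC(=O)/C(C)=C\COC(C)=O)[C@@H](O[Si](C)(C)C(C)(C)C)/C=C(\CBr)C(=O)OC | intermediate
27 | (Z)-enal of 26 (bromo-enal) | O=C/C=C(/C)C1=CC(=O)[C@@](C)(O1)[C@@H](OC(=O)/C(C)=C\COC(C)=O)[C@@H](O[Si](C)(C)C(C)(C)C)/C=C(\CBr)C(=O)OC | intermediate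
28 | ten-membered C6-hydroxy methyl ester (6R,7S,8S,9S,10S), lactone not yet closed | C=C(C(=O)OC)[C@H]1[C@H](O)/C=C(/C)C2=CC(=O)[C@@](C)(O2)[C@@H](OC(=O)/C(C)=C\COC(C)=O)[C@H]1O[Si](C)(C)C(C)(C)C | intermediate
29 | 8-O-TBS ether of the target | C=C1C(=O)O[C@@H]2/C=C(/C)C3=CC(=O)[C@@](C)(O3)[C@@H](OC(=O)/C(C)=C\COC(C)=O)[C@@H](O[Si](C)(C)C(C)(C)C)[C@@H]12 | intermediate
30 | (6R,7R,8S,9S,10S)-9-{[(2Z)-4-acetoxy-2-methylbut-2-enoyl]oxy}-8-hydroxy-1-oxo-3,10-epoxygermacra-2,4Z,11(13)-trien-12,6-olide (CNP0523348.1) | C=C1C(=O)O[C@@H]2/C=C(/C)C3=CC(=O)[C@@](C)(O3)[C@@H](OC(=O)/C(C)=C\COC(C)=O)[C@@H](O)[C@@H]12 | target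

**Step count and risks**

Total step count: 21. Longest linear sequence: 17 (steps 1–6, 8, 9, 13–21).

Steps most likely to fail:

1. Step 13 (Proposed new method). The cationic gold/acid medium may trigger an acyl-shift (Meinwald-type) isomerisation of the 2-acyl oxirane, or plain hydro-acyloxylation of the ynone, before the oxirane oxygen engages C3; SN2 opening at the congested C9 may also be too slow. Fallback with known chemistry, setting out from 12 and coming back at 20: titanium(IV) isopropoxide-mediated regioselective C-3 opening of the 2,3-epoxy alcohol 12 by acid 18 (inversion at C9, C10–O kept) should give the C9 ester diol F1; MnO2 oxidation of its propargylic carbinol should give the α′-hydroxy ynone F2; the established gold(I)- or diethylamine-mediated 5-endo cyclisation of α′-hydroxy ynones then closes the furanone directly to 20.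

2. Step 20. Intermolecular coupling or reduction of the allylic bromide may compete with ring closure, and closure through the alternative chair would give the cis-fused lactone or the C7 epimer, because the stereochemical course rests on macrocyclic control alone. Fallback, setting out from 25 and coming back at 29: palladium-catalysed borylation of the allylic bromide with bis(pinacolato)diboron should give the 2-(methoxycarbonyl)allylboronate F3; DDQ removal of the PMB group gives the allylic alcohol F4 and Dess–Martin oxidation the boronate enal F5. F5 is then closed by intramolecular allylboration through a closed six-membered transition state, with lactonisation to 29; this works without a reductant, and the thermal and Brønsted-acid-catalysed modes are known to lead to opposite cis/trans lactone series, which gives a handle on the C6/C7 relationship.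

3. Step 16. During the slow amine-catalysed reaction the enolisable α-silyloxy aldehyde may lose the C9 carboxylate by β-elimination (E1cB) or epimerise at C8. Fallback, setting out from 22 and coming back at 24: hydroalumination of methyl propiolate with DIBAL-H/NMO gives the [1-(methoxycarbonyl)vinyl]diisobutylaluminium reagent F6, which adds to aldehydes at 0 °C without amine base (vinylalumination) and should give 24 directly.

**Further compounds**

F1 | step 13 | C9 ester diol: (4Z)-1,2-dihydroxy hex-4-en-2-yne from Ti-mediated opening of 12 by 18 (C1 epimers; C8 S, C9 S, C10 R) | OC(C#C/C(C)=C\COCc1ccc(OC)cc1)[C@@](C)(O)[C@@H](OC(=O)/C(C)=C\COC(C)=O)[C@@H](O[Si](C)(C)C(C)(C)C)CO[Si](C)(C)C(C)(C)C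
F2 | step 13 | α′-hydroxy ynone (C10 tertiary OH, C9 ester) | O=C(C#C/C(C)=C\COCc1ccc(OC)cc1)[C@@](C)(O)[C@@H](OC(=O)/C(C)=C\COC(C)=O)[C@@H](O[Si](C)(C)C(C)(C)C)CO[Si](C)(C)C(C)(C)C
F3 | step 20 | pinacol allylboronate corresponding to bromide 25 (C6 PMB ether) | COc1ccc(COC/C=C(/C)C2=CC(=O)[C@@](C)(O2)[C@@H](OC(=O)/C(C)=C\COC(C)=O)[C@@H](O[Si](C)(C)C(C)(C)C)/C=C(\CB3OC(C)(C)C(C)(C)O3)C(=O)OC)cc1
F4 | step 20 | C6 allylic alcohol of F3 | OC/C=C(/C)C1=CC(=O)[C@@](C)(O1)[C@@H](OC(=O)/C(C)=C\COC(C)=O)[C@@H](O[Si](C)(C)C(C)(C)C)/C=C(\CB2OC(C)(C)C(C)(C)O2)C(=O)OC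
F5 | step 20 | (Z)-enal of F4 (boronate enal) | O=C/C=C(/C)C1=CC(=O)[C@@](C)(O1)[C@@H](OC(=O)/C(C)=C\COC(C)=O)[C@@H](O[Si](C)(C)C(C)(C)C)/C=C(\CB2OC(C)(C)C(C)(C)O2)C(=O)OC
F6 | step 16 | [1-(methoxycarbonyl)vinyl]diisobutylaluminium | COC(=O)C(=C)[Al](CC(C)C)CC(C)C
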